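**Retrosynthetic overview**
Atom names: lactone O1, C2 (quaternary), C3, C4, C5 (C=O); C1' is the CH(CO2H) carbon. The enabling feature is that C5 and the carboxyl carbon on C1' are linked through C4–C3–C2–C1', so these two carboxyls are the cleaved C=C of a cyclohex-3-ene. In that ring, C2 (bearing O and a carboxyl) and C1' (bearing the chain) form the ortho pattern of a Diels–Alder adduct from a 1-alkyl diene and a 2-oxy-acrolein.
Disconnections: (a) the malate ester C–O, made last by regioselective opening of (R)-O-trifluoroacetylmalic anhydride 19 with the ω-alcohol 17; (b) the lactone C–O; (c) oxidative cleavage back to cyclohexene 12; (d) [4+2] union of (E)-diene 7 and 2-acetoxyacrolein 11, which forms the lactone C3–C4 bond and the C2–C1' bond and sets both stereocentres.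
Diene 7 comes from 3-sulfolene by α-alkylation and cheletropic loss of SO2; dienophile 11 comes from 2,2-dimethyl-1,3-dioxan-5-one by enol acetylation and retro-hetero-Diels–Alder loss of acetone.
Ring order: the cyclohexene is closed in step 7 (temporary, opened in step 8); the γ-lactone is closed in step 9.

Key step: step 7

Assumption: 2-acetoxyacrolein is taken to bind the chiral boron cation through its formyl group in the same s-trans arrangement as 2-bromoacrolein and methacrolein, so that the (S)-catalyst exposes the Re face of C2 of the enal.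

**Route**

Step 1
Reactants: 1 10-bromodecan-1-ol
Product: 2 (10-bromodecyloxy)(tert-butyl)dimethylsilane
Conditions: TBSCl, imidazole, DMF, 0 °C to rt
Reagents that add atoms: tert-butyldimethylsilyl chloride, CC(C)(C)[Si](C)(C)Cl
Why: Imidazole-promoted silylation of a primary alcohol masks the hydroxyl for the strongly basic alkylation of step 3.

Step 2
Reactants: 2 (10-bromodecyloxy)(tert-butyl)dimethylsilane
Product: 3 tert-butyl[(10-iododecyl)oxy]dimethylsilane
Conditions: NaI, acetone, reflux
Reagents that add atoms: sodium iodide, [Na+].[I-]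
Why: Finkelstein halide exchange, driven by precipitation of NaBr, provides the iodide needed for alkylation at −78 °C.

Step 3
Reactants: 3 tert-butyl[(10-iododecyl)oxy]dimethylsilane; 4 3-sulfolene (2,5-dihydrothiophene 1,1-dioxide)
Product: 6 rac-2-{10-[(tert-butyldimethylsilyl)oxy]decyl}-2,5-dihydrothiophene 1,1-dioxide, via 2-lithio-3-sulfolene 5 (not isolated)
Conditions: LiN(SiMe3)2 added to 3 and 4 (excess), THF–HMPA, −78 °C
Reagents that add atoms: none
Why: Alkylation of an α-sulfonyl carbanion: deprotonation of 3-sulfolene in the presence of the iodide lets SN2 capture at C2 outrun ring opening of the anion; the new stereocentre is racemic and is destroyed in step 4.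

Step 4
Reactants: 6 rac-2-{10-[(tert-butyldimethylsilyl)oxy]decyl}-2,5-dihydrothiophene 1,1-dioxide
Product: 7 tert-butyldimethyl{[(11E)-tetradeca-11,13-dien-1-yl]oxy}silane
Conditions: toluene, 110 °C
Reagents that add atoms: none
Why: Thermal cheletropic extrusion of SO2 is disrotatory with the 2-substituent turning outwards, so the (E)-1-alkyl diene should form stereospecifically.

Step 5
Reactants: 8 2,2-dimethyl-1,3-dioxan-5-one
Product: 10 2,2-dimethyl-4H-1,3-dioxin-5-yl acetate, via potassium dioxinolate 9 (not isolated)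
Conditions: KN(SiMe3)2, THF, −78 °C; then Ac2O, −78 to 0 °C
Reagents that add atoms: acetic anhydride, CC(=O)OC(C)=O
Why: O-acylation of the potassium enolate of an α,α'-dioxygenated ketone with an anhydride gives the enol ester.

Step 6
Reactants: 10 2,2-dimethyl-4H-1,3-dioxin-5-yl acetate
Product: 11 2-acetoxyacrolein (3-oxoprop-1-en-2-yl acetate)
Conditions: toluene, 120 °C, sealed tube; acetone removed, solution used directly
Reagents that add atoms: none
Why: Retro-hetero-Diels–Alder fragmentation of the 4H-1,3-dioxin releases volatile acetone and the 2-acyloxy enal.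

Step 7
Reactants: 7 tert-butyldimethyl{[(11E)-tetradeca-11,13-dien-1-yl]oxy}silane; 11 2-acetoxyacrolein
Product: 12 (1R,2R)-2-{10-[(tert-butyldimethylsilyl)oxy]decyl}-1-formylcyclohex-3-en-1-yl acetate
Conditions: (S)-tetrahydro-1-(2-methylphenyl)-3,3-diphenyl-1H,3H-pyrrolo[1,2-c][1,3,2]oxazaborole (C24H24BNO, 20 mol %), (CF3SO2)2NH (16 mol %), CH2Cl2, −78 °C
Reagents that add atoms: none
Why: The triflimide-activated (S)-oxazaborolidine should bind the formyl oxygen of 11 (formyl C–H···O contact, s-trans enal stacked on a phenyl group), and the diene should add to the open Re face of C2 in a concerted, asynchronous [4+2] cycloaddition in which the bond between the dienophile CH2 and the unsubstituted diene terminus (the later lactone C3–C4 bond) is the more advanced and the bond between the dienophile α-carbon and the alkyl-bearing diene terminus (the later C2–C1' bond) completes the ring. The closest known reaction types are oxazaborolidinium-catalysed Diels–Alder reactions of 2-bromoacrolein and methacrolein with open-chain dienes and Lewis acid-catalysed cycloadditions of 2-acyloxyacroleins. The cyclohexene is closed by an intermolecular suprafacial [4π+2π] cycloaddition of two acyclic partners without a tether. The quaternary centre C1 is controlled by the catalyst (facial selectivity); the neighbouring C2 is controlled by the (E)-geometry of the diene together with the endo orientation of the boron-bound formyl group, which places CHO cis to the alkyl chain. The step needs ortho regioselectivity (largest HOMO coefficient at the unsubstituted diene terminus, largest LUMO coefficient at the acrolein CH2), endo selectivity (expected for a Lewis acid-bound formyl group with an open-chain (E)-diene, which lacks the bridging CH2 that turns 2-substituted acroleins exo with cyclopentadiene), and [4+2] rather than [4+3] reactivity (secured by an acyloxy rather than a silyloxy group).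

Step 8
Reactants: 12 (1R,2R)-2-{10-[(tert-butyldimethylsilyl)oxy]decyl}-1-formylcyclohex-3-en-1-yl acetate
Product: 15 (3R,4S)-3-acetoxy-14-[(tert-butyldimethylsilyl)oxy]tetradecane-1,3,4-tricarboxylic acid, via ozonide 13 (not isolated), via trialdehyde 14 (not isolated)
Conditions: O3, CH2Cl2, −78 °C; PPh3, −78 °C to rt; then NaClO2, NaH2PO4, 2-methyl-2-butene, t-BuOH–H2O, 0 °C to rt
Reagents that add atoms: ozone, O=[O+][O-]; sodium chlorite, [Na+].[O-]Cl=O
Why: Criegee ozonolysis of the only C=C with reductive work-up, followed by Pinnick chlorite oxidation of all three formyl groups at buffered pH, turns ring carbons C3 and C4 into the two carboxyls without breaking a bond at either stereocentre.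

Step 9
Reactants: 15 (3R,4S)-3-acetoxy-14-[(tert-butyldimethylsilyl)oxy]tetradecane-1,3,4-tricarboxylic acid
Product: 17 (2R)-2-[(1S)-1-carboxy-11-hydroxyundecyl]-5-oxotetrahydrofuran-2-carboxylic acid, via hydroxy triacid silyl ether 16 (not isolated)
Conditions: LiOH, THF–H2O, 45 °C; then 2 M HCl to pH 1, 45 °C
Reagents that add atoms: none
Why: Saponification of the tertiary acetate, then acidification, which cleaves the silyl ether and closes the γ-lactone by 5-exo-trig acyl substitution of the tertiary hydroxyl on the CH2CH2CO2H arm (the only carboxyl able to form an unstrained ring); no bond at either stereocentre is broken.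

Step 10
Reactants: 18 (R)-malic acid
Product: 19 (R)-2,5-dioxotetrahydrofuran-3-yl trifluoroacetate ((R)-O-trifluoroacetylmalic anhydride)
Conditions: (CF3CO)2O, neat, 0 °C to rt; volatiles removed in vacuo
Reagents that add atoms: trifluoroacetic anhydride, O=C(OC(=O)C(F)(F)F)C(F)(F)F
Why: Trifluoroacetic anhydride O-acylates the hydroxyl and dehydrates the diacid to the five-membered cyclic anhydride via a mixed anhydride, without touching the stereocentre.

Step 11
Reactants: 17 (2R)-2-[(1S)-1-carboxy-11-hydroxyundecyl]-5-oxotetrahydrofuran-2-carboxylic acid; 19 (R)-O-trifluoroacetylmalic anhydride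
Product: 21 (2R)-2-[(1S)-1-carboxy-11-{[(2R)-3-carboxy-2-hydroxypropanoyl]oxy}undecyl]-5-oxotetrahydrofuran-2-carboxylic acid, via trifluoroacetate ester 20 (not isolated)
Conditions: THF, 0 °C to rt; then H2O, rt
Reagents that add atoms: none
Why: Alcoholysis of the unsymmetrical cyclic anhydride should occur at the carbonyl next to the carbon bearing the electron-withdrawing trifluoroacetoxy group, giving the 1-ester with the CH2CO2H arm free; the labile trifluoroacetate is hydrolysed on aqueous work-up.

**Compound list**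
1 | 10-bromodecan-1-ol | OCCCCCCCCCCBr | starting material
2 | (10-bromodecyloxy)(tert-butyl)dimethylsilane | CC(C)(C)[Si](C)(C)OCCCCCCCCCCBr | intermediate
3 | tert-butyl[(10-iododecyl)oxy]dimethylsilane | CC(C)(C)[Si](C)(C)OCCCCCCCCCCI | intermediate
4 | 3-sulfolene (2,5-dihydrothiophene 1,1-dioxide) | O=S1(=O)CC=CC1 | starting material
5 | 2-lithio-2,5-dihydrothiophene 1,1-dioxide (not isolated) | [Li+].O=S1(=O)[CH-]C=CC1 | intermediate
6 | rac-2-{10-[(tert-butyldimethylsilyl)oxy]decyl}-2,5-dihydrothiophene 1,1-dioxide | CC(C)(C)[Si](C)(C)OCCCCCCCCCCC1C=CCS1(=O)=O | intermediate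
7 | tert-butyldimethyl{[(11E)-tetradeca-11,13-dien-1-yl]oxy}silane | CC(C)(C)[Si](C)(C)OCCCCCCCCCC/C=C/C=C | intermediate
8 | 2,2-dimethyl-1,3-dioxan-5-one | CC1(C)OCC(=O)CO1 | starting material
9 | potassium 2,2-dimethyl-4H-1,3-dioxin-5-olate (not isolated) | [K+].[O-]C1=COC(C)(C)OC1 | intermediate
10 | 2,2-dimethyl-4H-1,3-dioxin-5-yl acetate | CC(=O)OC1=COC(C)(C)OC1 | intermediate
11 | 2-acetoxyacrolein (3-oxoprop-1-en-2-yl acetate) | CC(=O)OC(=C)C=O | intermediate
12 | (1R,2R)-2-{10-[(tert-butyldimethylsilyl)oxy]decyl}-1-formylcyclohex-3-en-1-yl acetate | CC(C)(C)[Si](C)(C)OCCCCCCCCCC[C@@H]1C=CCC[C@]1(OC(C)=O)C=O | intermediate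
13 | ozonide (1,2,4-trioxolane) of 12, mixture at the two acetal carbons (not isolated) | CC(C)(C)[Si](C)(C)OCCCCCCCCCC[C@@H]1C2OOC(O2)CC[C@]1(OC(C)=O)C=O | intermediate
14 | (3R,4S)-3-acetoxy-14-[(tert-butyldimethylsilyl)oxy]tetradecane-1,3,4-tricarbaldehyde (not isolated) | CC(C)(C)[Si](C)(C)OCCCCCCCCCC[C@H](C=O)[C@@](OC(C)=O)(C=O)CCC=O | intermediate
15 | (3R,4S)-3-acetoxy-14-[(tert-butyldimethylsilyl)oxy]tetradecane-1,3,4-tricarboxylic acid | CC(C)(C)[Si](C)(C)OCCCCCCCCCC[C@H](C(=O)O)[C@@](OC(C)=O)(C(=O)O)CCC(=O)O | intermediate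
16 | (3R,4S)-14-[(tert-butyldimethylsilyl)oxy]-3-hydroxytetradecane-1,3,4-tricarboxylic acid (not isolated) | CC(C)(C)[Si](C)(C)OCCCCCCCCCC[C@H](C(=O)O)[C@@](O)(C(=O)O)CCC(=O)O | intermediate
17 | (2R)-2-[(1S)-1-carboxy-11-hydroxyundecyl]-5-oxotetrahydrofuran-2-carboxylic acid | OCCCCCCCCCC[C@H](C(=O)O)[C@@]1(C(=O)O)CCC(=O)O1 | intermediate
18 | (R)-malic acid | O=C(O)C[C@@H](O)C(=O)O | starting material
19 | (R)-2,5-dioxotetrahydrofuran-3-yl trifluoroacetate | O=C1C[C@@H](OC(=O)C(F)(F)F)C(=O)O1 | intermediate
20 | O-trifluoroacetyl derivative of 21 at the malate hydroxyl (not isolated) | O=C(O)C[C@@H](OC(=O)C(F)(F)F)C(=O)OCCCCCCCCCC[C@H](C(=O)O)[C@@]1(C(=O)O)CCC(=O)O1 | intermediate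
21 | (2R)-2-[(1S)-1-carboxy-11-{[(2R)-3-carboxy-2-hydroxypropanoyl]oxy}undecyl]-5-oxotetrahydrofuran-2-carboxylic acid | O=C(O)C[C@@H](O)C(=O)OCCCCCCCCCC[C@H](C(=O)O)[C@@]1(C(=O)O)CCC(=O)O1 | target

**Step count and risks**
Total steps: 11. Longest linear sequence: 8 (steps 1, 2, 3, 4, 7, 8, 9, 11).

Most likely to fail:

1. Step 7. The chiral boron cation may discriminate the enal faces or the endo and exo modes poorly, may be arrested by binding at the acetoxy carbonyl, or may trigger acid-induced oligomerisation of the diene. The fallback sets out from 7 and 11 and replaces asymmetric catalysis by resolution. BF3·OEt2-catalysed cycloaddition (CH2Cl2, −78 °C) should give the racemic cis adduct F1, and Pinnick oxidation should give the racemic acetoxy acid F2. Crystallisation with 1-phenylethylamine of the appropriate hand should give the ammonium salt F3 of the (1R,2R)-acid, and acidification frees the (1R,2R)-acetoxy acid F4. This is ozonised (O3; PPh3) through the ozonide acid F5 and the dialdehyde acid F6 (neither isolated) and oxidised with NaClO2 to rejoin the route at 15.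

2. Step 11. Attack at the distal anhydride carbonyl would give the isomeric 4-ester; acylation of the limiting alcohol may be incomplete; and mixed anhydrides with the two free carboxyls may scramble acyl groups. The fallback sets out from 17 and 18 and fixes the ester position by carboxylate alkylation. Compound 17 is converted into the dibenzyl ester F7 (BnBr, Cs2CO3, DMF) and then into the primary iodide F8 (I2, PPh3, imidazole). Separately, 18 gives the acetonide acid F9 (2,2-dimethoxypropane, TsOH), its benzyl ester F10 (BnBr, Et3N), and after mild aqueous acid hydrolysis the 4-benzyl hydrogen (R)-malate F11. SN2 displacement of iodide in F8 by the cesium salt of F11 (Cs2CO3, DMF) should give the tribenzyl ester F12, and hydrogenolysis (H2, 10% Pd/C, EtOAc) returns to the route at 21.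

3. Step 3. The sulfolenyl anion may ring-open before the slow alkylation by an unactivated iodide, and 2,5-dialkylation may compete. The fallback sets out from 3 and builds the diene by cross-coupling. Alkynylation with lithium acetylide–ethylenediamine complex in DMSO should give the terminal alkyne F13. Cp2Zr(H)Cl-catalysed hydroboration with pinacolborane should give the (E)-alkenylboronate F14. Suzuki–Miyaura coupling with vinyl bromide (Pd(PPh3)4, aq. NaOH, THF), with retention of alkene geometry, returns to the route at 7.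

**Further compounds**
F1 | step 7 | racemic cis adduct, (1R,2R) and (1S,2S) forms of 12 | CC(C)(C)[Si](C)(C)OCCCCCCCCCC[C@@H]1C=CCC[C@]1(OC(C)=O)C=O.CC(C)(C)[Si](C)(C)OCCCCCCCCCC[C@H]1C=CCC[C@@]1(OC(C)=O)C=O
F2 | step 7 | racemic cis-1-acetoxy-2-{10-[(tert-butyldimethylsilyl)oxy]decyl}cyclohex-3-ene-1-carboxylic acid | CC(C)(C)[Si](C)(C)OCCCCCCCCCC[C@@H]1C=CCC[C@]1(OC(C)=O)C(=O)O.CC(C)(C)[Si](C)(C)OCCCCCCCCCC[C@H]1C=CCC[C@@]1(OC(C)=O)C(=O)O
F3 | step 7 | 1-phenylethylammonium (1R,2R)-1-acetoxy-2-{10-[(tert-butyldimethylsilyl)oxy]decyl}cyclohex-3-ene-1-carboxylate (one enantiomer of the amine, its stereochemistry not shown) | CC(C)(C)[Si](C)(C)OCCCCCCCCCC[C@@H]1C=CCC[C@]1(OC(C)=O)C(=O)[O-].CC([NH3+])c1ccccc1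
F4 | step 7 | (1R,2R)-1-acetoxy-2-{10-[(tert-butyldimethylsilyl)oxy]decyl}cyclohex-3-ene-1-carboxylic acid | CC(C)(C)[Si](C)(C)OCCCCCCCCCC[C@@H]1C=CCC[C@]1(OC(C)=O)C(=O)O
F5 | step 7 | ozonide of F4, mixture at the two acetal carbons | CC(C)(C)[Si](C)(C)OCCCCCCCCCC[C@@H]1C2OOC(O2)CC[C@]1(OC(C)=O)C(=O)O
F6 | step 7 | (2R,3S)-2-acetoxy-13-[(tert-butyldimethylsilyl)oxy]-3-formyl-2-(3-oxopropyl)tridecanoic acid | CC(C)(C)[Si](C)(C)OCCCCCCCCCC[C@H](C=O)[C@@](OC(C)=O)(C(=O)O)CCC=O
F7 | step 11 | benzyl (2R)-2-[(1S)-1-(benzyloxycarbonyl)-11-hydroxyundecyl]-5-oxotetrahydrofuran-2-carboxylate | OCCCCCCCCCC[C@H](C(=O)OCc1ccccc1)[C@@]1(C(=O)OCc2ccccc2)CCC(=O)O1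
F8 | step 11 | benzyl (2R)-2-[(1S)-1-(benzyloxycarbonyl)-11-iodoundecyl]-5-oxotetrahydrofuran-2-carboxylate | ICCCCCCCCCC[C@H](C(=O)OCc1ccccc1)[C@@]1(C(=O)OCc2ccccc2)CCC(=O)O1
F9 | step 11 | (R)-2-(2,2-dimethyl-5-oxo-1,3-dioxolan-4-yl)acetic acid | CC1(C)O[C@H](CC(=O)O)C(=O)O1
F10 | step 11 | benzyl (R)-2-(2,2-dimethyl-5-oxo-1,3-dioxolan-4-yl)acetate | CC1(C)O[C@H](CC(=O)OCc2ccccc2)C(=O)O1
F11 | step 11 | (R)-4-(benzyloxy)-2-hydroxy-4-oxobutanoic acid | O=C(OCc1ccccc1)C[C@@H](O)C(=O)O
F12 | step 11 | tribenzyl ester of 21 (both lactone-side carboxyls and the malate CH2CO2H as benzyl esters) | O=C(OCc1ccccc1)C[C@@H](O)C(=O)OCCCCCCCCCC[C@H](C(=O)OCc1ccccc1)[C@@]1(C(=O)OCc2ccccc2)CCC(=O)O1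
F13 | step 3 | tert-butyl(dodec-11-yn-1-yloxy)dimethylsilane | CC(C)(C)[Si](C)(C)OCCCCCCCCCCC#C
F14 | step 3 | tert-butyldimethyl{[(11E)-12-(4,4,5,5-tetramethyl-1,3,2-dioxaborolan-2-yl)dodec-11-en-1-yl]oxy}silane | CC(C)(C)[Si](C)(C)OCCCCCCCCCC/C=C/B1OC(C)(C)C(C)(C)O1
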